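## The problem

Compound 19 is an acyclic 2-arylglycerol derivative. One fully substituted carbon (C2 of the propane chain) carries the 5-hydroxy-2-methoxy-4-methylphenyl ring, a free tertiary hydroxyl and two CH2O arms, one acetylated and one esterified with (E)-2-methylbut-2-enoic (tiglic) acid. No ring other than the arene has to be made; the work is to build the chain around this carbon and to tell its two arms apart. C2 is the only stereocenter (R), and it is a stereocenter only because the arms carry different acyl groups. Nothing else in the molecule can control it, so its configuration has to come from a chiral catalyst. Any intermediate with one acylated and one free primary arm is therefore configurationally fragile: an acyl shift from one arm to the other, directly or by way of the tertiary hydroxyl, gives the enantiomer. The tiglate alkene will not survive oxidative alkene cleavage or hydrogenation, both esters are base-labile, the tertiary benzylic alcohol on an electron-rich ring ionises in strong acid, and the para-oxygenated phenol is acidic and easily oxidised, so it must stay masked to the end. The feature that opens the key step is C2 itself: if one CH2O arm is carried as a vinyl group, C2 becomes the substituted terminus of an allyl unit flanked by the aryl group and the other CH2O arm, so a cyclic carbonate spanning the tertiary oxygen and that arm can be ionised by zerovalent palladium and the tertiary C–O bond re-made with water under ligand control.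

## Retrosynthesis

19 ⇒ 18. The aryl O–Si bond is cut last. A free phenol would quench the organometallic steps, compete in both acylations and make the ring far more vulnerable to the oxidative alkene cleavage; a benzyl ether would need hydrogenolysis (which threatens the tiglate alkene) and an acetal would need acid (which threatens the benzylic carbinol). A triisopropylsilyl ether comes off with buffered fluoride, which touches neither ester. The forward step only has to keep the medium non-basic.

18 ⇒ 16 + 17. The acyl–O bond of the tiglate is cut before that of the acetate, because the tiglate alkene cannot be present when the one-carbon arm is generated by alkene cleavage. Tigloyl chloride 17 delivers the E-alkene intact. Precursor 16 is five carbons smaller; the forward step must acylate the primary hydroxyl beside the tertiary one and do so before the acetate of 16 can move.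

16 ⇒ 15 ⇒ 13 ⇒ 12. The free CH2OH arm of 16 is traced to aldehyde 15 and this to the vinyl group of 13 (C=C cleavage, one carbon excised); the acetate of 13 is traced to the primary hydroxyl of diol 12. Carrying one arm as a vinyl group means the two arms are chemically different from the moment the stereocenter is formed, so no selective deprotection of two like groups is needed. The forward steps require primary-selective acetylation, an alkene cleavage that spares the arene and does not over-cleave the α-hydroxy aldehyde, and a reduction cold enough to leave the acetate in place.

12 ⇒ 10 + 11. The tertiary C–O bond is cut: diol 12 is made from racemic vinyl carbonate 10 and water 11 by palladium-catalysed decarboxylative allylic substitution. Against cutting the aryl–C2 bond or desymmetrising two like arms, this cut lets a racemic, easily made precursor converge on one enantiomer, and it places the stereocenter in a compound (12) that has no acyl group to shift. The forward reaction must deliver the branched regioisomer and high enantioselectivity on an ortho-methoxyaryl substrate.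

10 ⇒ 8, and 8 ⇒ 6 + 7. The two C–O bonds of the carbonate are traced to the tertiary hydroxyl and the CH2Cl group of chlorohydrin 8 by a carboxylative ring closure. The C2–vinyl bond of 8 is cut to chloroketone 6 and vinylmagnesium bromide 7. No stereocontrol is asked for here, since 10 is used as the racemate.

6 ⇒ 5 + 4, and 5 ⇐ 3 ⇐ 2 ⇐ 1. The aryl–carbonyl bond is cut to aryllithium 5 and the chloroacetyl Weinreb amide 4. Aryllithium 5 comes from bromide 3, and 3 from silyl ether 2 of commercial 4-methoxy-2-methylphenol 1 by bromination at the one position that is ortho to OCH3 and para to CH3. The forward steps need regioselective bromination and a clean single acylation.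

## Roads not taken

Alternative 1: The aryl–C2 bond is cut. Arylboronic acid A1 (from 3 by lithiation to 5 and borylation) would add to the ketone carbonyl of ethyl 3-(benzyloxy)-2-oxopropanoate A2 under a rhodium catalyst with a chiral diene ligand, giving hydroxy ester A3 with the stereocenter set during C–C bond formation.
- Merits: the route is convergent, no carbon is excised, and the arms arrive different (CH2OBn against CO2Et). Ester reduction, acetylation and hydrogenolysis would reach 16, so the whole route is about two steps shorter than the chosen one.
- Weak points: A2 is enolisable and hydrates readily; the catalyst has to distinguish CO2Et from CH2OBn, two groups of similar size; and A1 is an electron-rich ortho-alkoxy boronic acid, prone to protodeboronation and slow to add as a hindered aryl–rhodium species. A2 also has to be prepared, and the route still passes through migration-prone 16.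
- Comparison: this road is better on step count and atom economy. The chosen plan sets against it a stereo-defining step that operates on exactly the substrate class for which it is established (4-aryl-4-vinyl dioxolanones with water).

Alternative 2: No skeletal bond is cut at the stereo-defining stage. Achiral triol A4 (from 5 and a ketal-protected dihydroxyacetone, then acid) would be mono-acetylated on one enantiotopic CH2OH by a lipase with an enol acetate as acyl donor, giving monoacetate A5, which is the same compound as 16.
- Merits: about seven steps in all, four fewer than the chosen route; no transition metal; and the complementary enzymatic hydrolysis of the diacetate normally gives the opposite sense, so both enantiomers are in principle reachable.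
- Weak points: the prochiral carbon is fully substituted and carries a bulky ortho-substituted aryl group, a situation in which lipase selectivity is hard to predict. The sense of induction cannot be designed. The product of the stereo-defining step is the migration-prone monoacetate itself, formed over a long reaction time next to a free tertiary hydroxyl, so enantiomeric purity can erode while it is being created. Over-acylation to the achiral diacetate also costs material.
- Comparison: this road is clearly better on step economy. The chosen plan offers in return a stereocenter created in 12, which cannot racemise by acyl shift and can be assayed and upgraded before the labile stage is crossed in two short, cold operations, and an absolute sense chosen by the ligand antipode.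

Alternative 3: One CH2–O bond of an oxetane is cut. Oxetanol A7 (from 5 and oxetan-3-one A6) would be opened at one enantiotopic CH2 by tiglic acid A8 under a chiral phosphoric acid, giving hydroxy tiglate A9; acetylation and desilylation would finish the synthesis.
- Merits: about six steps, the shortest of all. The tiglate is installed in the stereo-defining step, and A9 carries the less mobile of the two acyl groups, so it is more robust than 16.
- Weak points: an intermolecular, enantioselective opening of a 3,3-disubstituted oxetane by a carboxylic acid has no close precedent; the known desymmetrisations rely on tethered or much stronger external nucleophiles. A 3-aryl-oxetan-3-ol with an electron-rich ring ionises at the benzylic C–OH under Brønsted acid, which diverts the substrate into carbocation chemistry instead of attack at CH2.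
- Comparison: if it worked it would roughly halve the route. The chosen plan is longer but rests on a documented reaction type and does not require a new method.

Key step: step 6

Assumption: which antipode of the chiral phosphoramidite gives the (R)-diol 12 with this ortho-methoxyaryl substrate is taken to be settled by a preliminary run with assignment of configuration; the route is written for that antipode, called L* (a BINOL-derived phosphoramidite with a chiral bis(1-arylethyl)amine unit).

Notation: Ar = 2-methoxy-4-methyl-5-(triisopropylsilyloxy)phenyl. Compounds 8, 9 and 10 are racemic. The descriptor at the carbinol carbon changes along the route (12 R, 13 R, 15 R, 16 S, 18 R, 19 R) only because substituent priorities change; no bond to that carbon is touched after step 6.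

## Route

Step 1
Reactants: 1 4-methoxy-2-methylphenol
Product: 2 (4-methoxy-2-methylphenoxy)triisopropylsilane
Conditions: TIPSCl, imidazole, DMF, rt
Reagents that add atoms: triisopropylsilyl chloride, CC(C)[Si](Cl)(C(C)C)C(C)C
Why: Imidazole-mediated O-silylation of a phenol; the bulky silyl ether removes the acidic proton for the organometallic steps and makes the silyloxy group a weaker ortho director than OCH3.

Step 2
Reactants: 2 (4-methoxy-2-methylphenoxy)triisopropylsilane
Product: 3 (5-bromo-4-methoxy-2-methylphenoxy)triisopropylsilane
Conditions: NBS, MeCN, 0 °C → rt
Reagents that add atoms: N-bromosuccinimide, O=C1CCC(=O)N1Br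
Why: Electrophilic aromatic bromination; the position ortho to OCH3 and para to CH3 is doubly activated and open, whereas the site between OCH3 and CH3 is flanked on both sides and the site next to the bulky silyloxy group is only singly activated.

Step 3
Reactants: 3 (5-bromo-4-methoxy-2-methylphenoxy)triisopropylsilane, 4 2-chloro-N-methoxy-N-methylacetamide
Product: 6 chloroketone (2-chloro-1-Ar-ethan-1-one), via aryllithium 5 (not isolated)
Conditions: n-BuLi, THF, −78 °C; then 4, −78 °C; sat. NH4Cl
Reagents that add atoms: none
Why: Bromine–lithium exchange followed by Weinreb ketone synthesis; the chelated tetrahedral adduct cannot add a second aryl group and releases the α-chloroketone on quench. The lithium sits meta to the silyloxy group, so no silyl migration is possible.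

Step 4
Reactants: 6 chloroketone (2-chloro-1-Ar-ethan-1-one), 7 vinylmagnesium bromide
Product: 8 racemic 1-chloro-2-Ar-but-3-en-2-ol
Conditions: THF, −78 → −40 °C; sat. NH4Cl at −40 °C
Reagents that add atoms: none
Why: Grignard 1,2-addition to the ketone, fast at low temperature and helped by chelation to the ortho-methoxy group; the cold quench prevents the magnesium alkoxide from closing onto the CH2Cl group. The product is racemic by design.

Step 5
Reactants: 8 racemic 1-chloro-2-Ar-but-3-en-2-ol
Product: 10 racemic 4-Ar-4-vinyl-1,3-dioxolan-2-one, via potassium carbonate half-ester 9 (not isolated)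
Conditions: CO2 (1 atm), K2CO3, DMF, rt → 40 °C
Reagents that add atoms: carbon dioxide, O=C=O
Why: Carboxylative cyclisation of a halohydrin: the tertiary alkoxide is captured by CO2 as its carbonate half-ester, which displaces the primary chloride in a 5-exo-tet closure. The CO2-buffered carbonate is mild enough for the aryl silyl ether.

Step 6
Reactants: 10 racemic 4-Ar-4-vinyl-1,3-dioxolan-2-one, 11 water
Product: 12 (2R)-2-Ar-but-3-ene-1,2-diol
Conditions: Pd2(dba)3·CHCl3 (2.5 mol %), phosphoramidite L* (10 mol %), BEt3 (cat.), 11 (excess), THF, rt
Reagents that add atoms: none
Why: Zerovalent palladium, formed from Pd2(dba)3·CHCl3 and L*, ionises the tertiary allylic C–O bond of either enantiomer of 10, and the carbonate anion loses CO2 to leave a zwitterionic π-allylpalladium complex with a pendant primary alkoxide. The two diastereomeric complexes interconvert by π-σ-π isomerisation through the unsubstituted CH2 terminus faster than they are trapped, so both enantiomers of 10 converge on one product (a dynamic kinetic asymmetric transformation). The alkoxide binds BEt3 and water as a borate that hands hydroxide to the adjacent aryl-bearing terminus; this forms the tertiary C–O bond, and it is here that the chiral ligand fixes the (R) configuration. The closest known reaction type is the palladium/phosphoramidite decarboxylative allylic substitution of 4-aryl-4-vinyl-1,3-dioxolan-2-ones with water under borane co-catalysis. No ring is closed; the carbonate ring is opened and lost. The step needs branched regioselectivity, which the cation-stabilising aryl group and delivery from the tethered alkoxide secure, and enantioselectivity, which the ligand secures by acting on the equilibrating π-allyl pair. The aryl silyl ether, the methyl ether and the vinyl group of the product are inert under these neutral conditions.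

Step 7
Reactants: 12 (2R)-2-Ar-but-3-ene-1,2-diol
Product: 13 (2R)-2-hydroxy-2-Ar-but-3-en-1-yl acetate
Conditions: Ac2O (1.1 equiv), pyridine, DMAP (cat.), CH2Cl2, 0 °C
Reagents that add atoms: acetic anhydride, CC(=O)OC(C)=O
Why: Nucleophile-catalysed acylation selective for the primary hydroxyl; the tertiary benzylic hydroxyl is too hindered to react with one equivalent of anhydride at 0 °C, and the stereocenter is not touched.

Step 8
Reactants: 13 (2R)-2-hydroxy-2-Ar-but-3-en-1-yl acetate
Product: 15 (2R)-2-hydroxy-2-Ar-3-oxopropyl acetate, via secondary ozonide 14 (not isolated)
Conditions: O3/O2, CH2Cl2, −78 °C, Sudan Red 7B as end-point indicator; then PPh3, −78 °C → rt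
Reagents that add atoms: ozone, [O-][O+]=O
Why: Ozonolysis with reductive work-up (Criegee mechanism); it is chosen over an OsO4/NaIO4 cleavage because periodate would cleave the α-hydroxy aldehyde and its triol precursor further, to the aryl ketone. The monosubstituted alkene takes up ozone much faster than the arene at −78 °C, the dye marks the end-point, and the allylic oxygens steer cycloreversion so that the carbonyl oxide forms on the CH2 fragment and not next to the carbinol.

Step 9
Reactants: 15 (2R)-2-hydroxy-2-Ar-3-oxopropyl acetate
Product: 16 (2S)-2,3-dihydroxy-2-Ar-propyl acetate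
Conditions: NaBH4, THF/MeOH, −78 °C; AcOH quench at −78 °C
Reagents that add atoms: none
Why: Borohydride reduction of an aldehyde, complete within minutes at −78 °C while esters are untouched; low temperature and an acidic quench keep the acetyl group from shifting to the new primary hydroxyl, which would invert the stereocenter.

Step 10
Reactants: 16 (2S)-2,3-dihydroxy-2-Ar-propyl acetate, 17 (E)-2-methylbut-2-enoyl chloride (tigloyl chloride)
Product: 18 (2R)-3-acetoxy-2-hydroxy-2-Ar-propyl (E)-2-methylbut-2-enoate
Conditions: pyridine, DMAP (cat.), CH2Cl2, 0 °C
Reagents that add atoms: none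
Why: Acylation of the only primary hydroxyl by an acid chloride; the tertiary hydroxyl does not compete. Pyridine, and not a trialkylamine, is used so that no vinylketene forms and the E-alkene is not deconjugated; once both arms are esterified the configuration is locked.

Step 11
Reactants: 18 (2R)-3-acetoxy-2-hydroxy-2-Ar-propyl (E)-2-methylbut-2-enoate
Product: 19 (2R)-3-acetoxy-2-hydroxy-2-(5-hydroxy-2-methoxy-4-methylphenyl)propyl (E)-2-methylbut-2-enoate
Conditions: TBAF, AcOH (1:1), THF, 0 °C, argon
Reagents that add atoms: none
Why: Fluoride cleavage of an aryl silyl ether, driven by Si–F bond formation; the acetic acid buffer protonates the phenoxide as it forms, so neither ester is cleaved or moved, and the inert atmosphere protects the free phenol from oxidation.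

## Compound list

1 | 4-methoxy-2-methylphenol | Cc1cc(OC)ccc1O | starting material
2 | (4-methoxy-2-methylphenoxy)triisopropylsilane | Cc1cc(OC)ccc1O[Si](C(C)C)(C(C)C)C(C)C | intermediate
3 | (5-bromo-4-methoxy-2-methylphenoxy)triisopropylsilane | Cc1cc(OC)c(Br)cc1O[Si](C(C)C)(C(C)C)C(C)C | intermediate
4 | 2-chloro-N-methoxy-N-methylacetamide | CON(C)C(=O)CCl | starting material
5 | [2-methoxy-4-methyl-5-(triisopropylsilyloxy)phenyl]lithium | [Li]c1cc(O[Si](C(C)C)(C(C)C)C(C)C)c(C)cc1OC | intermediate
6 | 2-chloro-1-[2-methoxy-4-methyl-5-(triisopropylsilyloxy)phenyl]ethan-1-one | O=C(CCl)c1cc(O[Si](C(C)C)(C(C)C)C(C)C)c(C)cc1OC | intermediate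
7 | vinylmagnesium bromide | C=C[Mg]Br | starting material
8 | racemic 1-chloro-2-[2-methoxy-4-methyl-5-(triisopropylsilyloxy)phenyl]but-3-en-2-ol | C=CC(O)(CCl)c1cc(O[Si](C(C)C)(C(C)C)C(C)C)c(C)cc1OC | intermediate
9 | racemic potassium 1-chloro-2-[2-methoxy-4-methyl-5-(triisopropylsilyloxy)phenyl]but-3-en-2-yl carbonate | C=CC(CCl)(OC(=O)[O-])c1cc(O[Si](C(C)C)(C(C)C)C(C)C)c(C)cc1OC.[K+] | intermediate
10 | racemic 4-[2-methoxy-4-methyl-5-(triisopropylsilyloxy)phenyl]-4-vinyl-1,3-dioxolan-2-one | C=CC1(COC(=O)O1)c1cc(O[Si](C(C)C)(C(C)C)C(C)C)c(C)cc1OC | intermediate
11 | water | O | starting material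
12 | (2R)-2-[2-methoxy-4-methyl-5-(triisopropylsilyloxy)phenyl]but-3-ene-1,2-diol | C=C[C@](O)(CO)c1cc(O[Si](C(C)C)(C(C)C)C(C)C)c(C)cc1OC | intermediate
13 | (2R)-2-hydroxy-2-[2-methoxy-4-methyl-5-(triisopropylsilyloxy)phenyl]but-3-en-1-yl acetate | C=C[C@](O)(COC(C)=O)c1cc(O[Si](C(C)C)(C(C)C)C(C)C)c(C)cc1OC | intermediate
14 | (2R)-2-hydroxy-2-[2-methoxy-4-methyl-5-(triisopropylsilyloxy)phenyl]-2-(1,2,4-trioxolan-3-yl)ethyl acetate, mixture of epimers at the trioxolane carbon | O1OC(OC1)[C@](O)(COC(C)=O)c2cc(O[Si](C(C)C)(C(C)C)C(C)C)c(C)cc2OC | intermediate
15 | (2R)-2-hydroxy-2-[2-methoxy-4-methyl-5-(triisopropylsilyloxy)phenyl]-3-oxopropyl acetate | O=C[C@](O)(COC(C)=O)c1cc(O[Si](C(C)C)(C(C)C)C(C)C)c(C)cc1OC | intermediate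
16 | (2S)-2,3-dihydroxy-2-[2-methoxy-4-methyl-5-(triisopropylsilyloxy)phenyl]propyl acetate | OC[C@](O)(COC(C)=O)c1cc(O[Si](C(C)C)(C(C)C)C(C)C)c(C)cc1OC | intermediate
17 | (E)-2-methylbut-2-enoyl chloride (tigloyl chloride) | C/C=C(\C)C(Cl)=O | starting material
18 | (2R)-3-acetoxy-2-hydroxy-2-[2-methoxy-4-methyl-5-(triisopropylsilyloxy)phenyl]propyl (E)-2-methylbut-2-enoate | C/C=C(\C)C(=O)OC[C@](O)(COC(C)=O)c1cc(O[Si](C(C)C)(C(C)C)C(C)C)c(C)cc1OC | intermediate
19 | (2R)-3-acetoxy-2-hydroxy-2-(5-hydroxy-2-methoxy-4-methylphenyl)propyl (E)-2-methylbut-2-enoate | C/C=C(\C)C(=O)OC[C@](O)(COC(C)=O)c1cc(O)c(C)cc1OC | target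

## Step count and risks

Total steps: 11. Longest linear sequence: 11 steps (1 → 19).

Step 6 (key step). The ortho-methoxy group may twist the aryl ring out of the allyl plane, so that ionisation is slow or the ligand discriminates the two faces poorly. Attack at the CH2 terminus (linear product) or attack of the alkoxide on a second π-allyl complex (oligomers) could also compete. The fallback is a resolution. Carbonate 10 would be hydrolysed (LiOH, THF/H2O, 0 °C) to the racemic diol F1, and F1 would be acetylated at its primary hydroxyl by a lipase with vinyl acetate. The fallback is written for the case that the enzyme acylates the (S)-enantiomer, giving the (S)-acetate F2 and leaving the (R)-diol, which is 12, so the route is rejoined at 12. If the enzyme prefers the (R)-enantiomer, the acetate formed is 13 itself and the route is rejoined one step later.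

Step 5. The alkoxide may close directly onto the CH2Cl group without taking up CO2, or carbonate in DMF may cleave the aryl silyl ether. The fallback starts from 8: NaH in THF at 0 °C would give the vinyl epoxide F3 on purpose, and F3 would take up CO2 (1 atm) under Pd(PPh3)4 in THF, through a π-allylpalladium alkoxide that is carboxylated and recloses at the substituted terminus, returning to the route at 10.

Step 8. Ozone may attack the electron-rich arene once the alkene is consumed, or the allylic alcohol may fragment with loss of a further carbon. The fallback starts from 13: the tertiary hydroxyl would be capped (TESOTf, 2,6-lutidine, CH2Cl2, −78 °C) to give the triethylsilyl ether F4. With that oxygen blocked, cleavage with OsO4 (cat.), NaIO4 and 2,6-lutidine in dioxane/water offers periodate only the terminal diol and would give the silyloxy aldehyde F5. HF·pyridine in THF at 0 °C would then remove the triethylsilyl group, returning to the route at 15.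

Step 9. In the alkoxyborate or the free diol, the acetyl group may move from one primary oxygen to the other, eroding enantiomeric purity, or be lost by methanolysis. The fallback starts from 12 and keeps every acyl group away until the arm is reduced:
- 2,2-dimethoxypropane with PPTS would give the acetonide F6.
- OsO4 (cat.) and NaIO4 with 2,6-lutidine would give the aldehyde F7; no free α-hydroxyl is present and no ozone is needed.
- NaBH4 in MeOH at 0 °C would give the alcohol F8.
- Tigloyl chloride 17 with pyridine would give the tiglate F9.
- Aqueous AcOH at 40 °C would release the hydroxy tiglate F10.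
- Ac2O with pyridine at 0 °C would acetylate the primary hydroxyl, returning to the route at 18.

The only acyl group then present beside a free primary hydroxyl is the sluggish tigloyl group, and only under non-basic conditions; the cost is two extra steps.

## Further compounds

F1 | step 6 | racemic 2-[2-methoxy-4-methyl-5-(triisopropylsilyloxy)phenyl]but-3-ene-1,2-diol | C=CC(O)(CO)c1cc(O[Si](C(C)C)(C(C)C)C(C)C)c(C)cc1OC
F2 | step 6 | (2S)-2-hydroxy-2-[2-methoxy-4-methyl-5-(triisopropylsilyloxy)phenyl]but-3-en-1-yl acetate | C=C[C@@](O)(COC(C)=O)c1cc(O[Si](C(C)C)(C(C)C)C(C)C)c(C)cc1OC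
F3 | step 5 | racemic triisopropyl[4-methoxy-2-methyl-5-(2-vinyloxiran-2-yl)phenoxy]silane | C=CC1(CO1)c2cc(O[Si](C(C)C)(C(C)C)C(C)C)c(C)cc2OC
F4 | step 8 | (2R)-2-[2-methoxy-4-methyl-5-(triisopropylsilyloxy)phenyl]-2-(triethylsilyloxy)but-3-en-1-yl acetate | C=C[C@](O[Si](CC)(CC)CC)(COC(C)=O)c1cc(O[Si](C(C)C)(C(C)C)C(C)C)c(C)cc1OC
F5 | step 8 | (2R)-2-[2-methoxy-4-methyl-5-(triisopropylsilyloxy)phenyl]-3-oxo-2-(triethylsilyloxy)propyl acetate | O=C[C@](O[Si](CC)(CC)CC)(COC(C)=O)c1cc(O[Si](C(C)C)(C(C)C)C(C)C)c(C)cc1OC
F6 | step 9 | (4R)-4-[2-methoxy-4-methyl-5-(triisopropylsilyloxy)phenyl]-2,2-dimethyl-4-vinyl-1,3-dioxolane | C=C[C@@]1(OC(C)(C)OC1)c2cc(O[Si](C(C)C)(C(C)C)C(C)C)c(C)cc2OC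
F7 | step 9 | (4R)-4-[2-methoxy-4-methyl-5-(triisopropylsilyloxy)phenyl]-2,2-dimethyl-1,3-dioxolane-4-carbaldehyde | O=C[C@@]1(OC(C)(C)OC1)c2cc(O[Si](C(C)C)(C(C)C)C(C)C)c(C)cc2OC
F8 | step 9 | {(4S)-4-[2-methoxy-4-methyl-5-(triisopropylsilyloxy)phenyl]-2,2-dimethyl-1,3-dioxolan-4-yl}methanol | OC[C@@]1(OC(C)(C)OC1)c2cc(O[Si](C(C)C)(C(C)C)C(C)C)c(C)cc2OC
F9 | step 9 | {(4R)-4-[2-methoxy-4-methyl-5-(triisopropylsilyloxy)phenyl]-2,2-dimethyl-1,3-dioxolan-4-yl}methyl (E)-2-methylbut-2-enoate | C/C=C(\C)C(=O)OC[C@@]1(OC(C)(C)OC1)c2cc(O[Si](C(C)C)(C(C)C)C(C)C)c(C)cc2OC
F10 | step 9 | (2R)-2,3-dihydroxy-2-[2-methoxy-4-methyl-5-(triisopropylsilyloxy)phenyl]propyl (E)-2-methylbut-2-enoate | C/C=C(\C)C(=O)OC[C@](O)(CO)c1cc(O[Si](C(C)C)(C(C)C)C(C)C)c(C)cc1OC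
A1 | alternative 1 | [2-methoxy-4-methyl-5-(triisopropylsilyloxy)phenyl]boronic acid | OB(O)c1cc(O[Si](C(C)C)(C(C)C)C(C)C)c(C)cc1OC
A2 | alternative 1 | ethyl 3-(benzyloxy)-2-oxopropanoate | CCOC(=O)C(=O)COCc1ccccc1
A3 | alternative 1 | ethyl (2S)-3-(benzyloxy)-2-hydroxy-2-[2-methoxy-4-methyl-5-(triisopropylsilyloxy)phenyl]propanoate | c1ccccc1COC[C@](O)(C(=O)OCC)c2cc(O[Si](C(C)C)(C(C)C)C(C)C)c(C)cc2OC
A4 | alternative 2 | 2-[2-methoxy-4-methyl-5-(triisopropylsilyloxy)phenyl]propane-1,2,3-triol | OCC(O)(CO)c1cc(O[Si](C(C)C)(C(C)C)C(C)C)c(C)cc1OC
A5 | alternative 2 | (2S)-2,3-dihydroxy-2-[2-methoxy-4-methyl-5-(triisopropylsilyloxy)phenyl]propyl acetate | OC[C@](O)(COC(C)=O)c1cc(O[Si](C(C)C)(C(C)C)C(C)C)c(C)cc1OC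
A6 | alternative 3 | oxetan-3-one | O=C1COC1
A7 | alternative 3 | 3-[2-methoxy-4-methyl-5-(triisopropylsilyloxy)phenyl]oxetan-3-ol | OC1(COC1)c2cc(O[Si](C(C)C)(C(C)C)C(C)C)c(C)cc2OC
A8 | alternative 3 | (E)-2-methylbut-2-enoic acid (tiglic acid) | C/C=C(\C)C(=O)O
A9 | alternative 3 | (2R)-2,3-dihydroxy-2-[2-methoxy-4-methyl-5-(triisopropylsilyloxy)phenyl]propyl (E)-2-methylbut-2-enoate | C/C=C(\C)C(=O)OC[C@](O)(CO)c1cc(O[Si](C(C)C)(C(C)C)C(C)C)c(C)cc1OC
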